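The numbers of this flask are invented, and the outcome is calculated.

The target forms at a rate set by the rate constant of its step times electrophile times dissolved nucleophile, and we ask how far that carries this flask.

electrophile 0.41 M; free base 3.00 equiv; gas 59 mM (held); time 2.0 h

- part of the electrophile that has reacted at 2.0 h
- share of the unused nucleophile that is free and not bound as protonated nucleophile, at 2.0 h

- where a step has two of a species, its rate is k times that concentration squared, and two are used at each turn
- at the start none of nucleophile is dissolved
- run time (flask): 2.0 h

    gas ⇌ nucleophile, rate k1*(csat - [nucleophile]) (k1 = 0.00581 s⁻¹, csat = 59 mM)
    acid set free + free base ⇌ salt of the base (K2 = 4.36 M⁻¹, k2 = 0.0237 M⁻¹ s⁻¹)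
    2 free base → self-condensation product (k3 = 3.85 × 10⁻⁴ M⁻¹ s⁻¹)
    nucleophile + acid set free ⇌ protonated nucleophile, settled at all times (K4 = 13000 M⁻¹)
    electrophile + nucleophile → acid set free + target (k5 = 0.00890 M⁻¹ s⁻¹)

If the nucleophile were held at its saturation value of 59 mM, the electrophile would decay as a pseudo-first-order species, with an exponent of 3.78 over the run. But none is dissolved at the start, and each turn draws two nucleophile: one enters the target and one takes up the acid set free. We expect that second draw because, at the start, binding to nucleophile outweighs binding to free base, 340 against 5.4.

Supply meets this draw within about 1.27 min, far shorter than the run. The demand ratio, two times the target rate constant times the charged electrophile, divided by the transfer coefficient, is 1.26. The rate per electrophile then stands below its saturated value by a factor of one over (one plus demand ratio times the fraction of electrophile left). That factor is 0.443 at the start.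

We replace its curve by a mean. Taking the end value as one gives a mean of 0.722 and 93.5 % reacted. At that conversion the end factor is 0.924, which lowers our figure by 1 percentage point to 92.5 %. We reckoned no free share.

The forecast gives 92 % and 12.3 %, holding that “the reaction is fed by gas transfer”.

The simulation gives 92.1 % and 12.4 %.

In this flask, with 35.9 % of the electrophile left at 1.00 h, the factor reads 0.689, and the nucleophile stood at 68.0 % of saturation. The neighbouring flask, charged with 0.16 M of electrophile, has a demand ratio of 0.490, so its factor starts at 0.671. The same two passes give 95.6 % reacted, and that flask reached 96.0 %.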